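**Retrosynthetic overview**

1. Feature: in the benzene ring of the indole, the adjacent carbons C5 and C6 carry Br and are flanked by C4–H and C7–H. This is the imprint of a symmetrical alkyne (C5–C6) set between the two terminal CH carbons (C4, C7) of a diyne whose inner carbons C3a and C7a are tied together through C3–C2–N1.
2. Endgame: 21 ⇐ double ipso-bromodesilylation of 19 ⇐ C2 lithiation/bromination of gramine 17 ⇐ Mannich reaction at C3 of indole 15 ⇐ dehydrogenation of indoline 14 ⇐ LiAlH4 reduction of carbamate 12 (the carbamate carbon becomes N–CH3).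
3. Key disconnection: C3a–C7a, C4–C5 and C6–C7 of 12 ⇐ ynamide diyne 10 + bis(trimethylsilyl)acetylene 11 under CpCo(CO)2.
4. Diyne 10 ⇐ but-3-yn-1-amine 1 + methyl chloroformate 2, C-silylation, copper-catalysed N-alkynylation with bromoalkyne 7, fluoride.
5. Ring order: the five-membered nitrogen ring and the benzene ring form together in step 5; the pyrrole ring is aromatised in step 7.

Key step: step 5

Assumption: silicon is kept at C5 and C6 until the last step, because the carbamate reduction (LiAlH4) and the C2 bromination (n-BuLi) would not spare aryl bromides but leave aryl silanes untouched.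

**Route**

Step 1
Reactants: 1 but-3-yn-1-amine; 2 methyl chloroformate
Product: 3 methyl but-3-yn-1-ylcarbamate
Conditions: aq NaOH (1.1 equiv), CH2Cl2, 0 °C to rt
Reagents that add atoms: none
Why: Schotten–Baumann N-acylation of a primary amine by a chloroformate, to which the terminal alkyne is inert.

Step 2
Reactants: 3 methyl but-3-yn-1-ylcarbamate
Product: 6 methyl [4-(trimethylsilyl)but-3-yn-1-yl]carbamate, via dilithiated carbamate 4 (not isolated), via N,C-bis(trimethylsilyl) carbamate 5 (not isolated)
Conditions: n-BuLi (2.2 equiv), THF, −78 °C; Me3SiCl (2.3 equiv), −78 to 0 °C; aq NH4Cl work-up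
Reagents that add atoms: chlorotrimethylsilane, C[Si](C)(C)Cl
Why: Dianion silylation: n-BuLi removes N–H and then the alkynyl C–H, both anions are silylated, and the labile N–Si bond is hydrolysed on aqueous work-up while the alkynyl C–Si bond stays.

Step 3
Reactants: 6 methyl [4-(trimethylsilyl)but-3-yn-1-yl]carbamate; 7 (bromoethynyl)triisopropylsilane
Product: 8 methyl N-[(triisopropylsilyl)ethynyl]-N-[4-(trimethylsilyl)but-3-yn-1-yl]carbamate
Conditions: CuSO4·5H2O (10 mol %), 1,10-phenanthroline (20 mol %), K3PO4 (2 equiv), toluene, 75 °C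
Reagents that add atoms: none
Why: Copper-catalysed N-alkynylation of an acyclic carbamate with a bromoalkyne (Ullmann-type amidative coupling); the silyl cap on the other alkyne prevents a competing Cadiot–Chodkiewicz coupling.

Step 4
Reactants: 8 methyl N-[(triisopropylsilyl)ethynyl]-N-[4-(trimethylsilyl)but-3-yn-1-yl]carbamate
Product: 10 methyl N-(but-3-yn-1-yl)-N-ethynylcarbamate, via mono-desilylated TIPS-ynamide 9 (not isolated)
Conditions: TBAF (2.2 equiv), wet THF, 0 °C, short reaction time; aq NH4Cl; used promptly
Reagents that add atoms: none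
Why: Fluoride-induced protodesilylation of both alkynylsilanes (the alkyl-alkyne SiMe3 first, then the ynamide Si(iPr)3), a standard way to terminal N-ethynyl carbamates, which are isolable when handled cold and without acid.

Step 5
Reactants: 10 methyl N-(but-3-yn-1-yl)-N-ethynylcarbamate; 11 bis(trimethylsilyl)acetylene
Product: 12 methyl 5,6-bis(trimethylsilyl)indoline-1-carboxylate
Conditions: CpCo(CO)2 (10 mol %), degassed 11 as solvent (large excess), reflux (ca. 135 °C), hν (visible lamp), syringe-pump addition of 10 over ca. 15 h
Reagents that add atoms: none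
Why: CpCo(CO)2 loses CO under heat and light, and the monovalent cobalt fragment binds both alkynes of 10 and couples them oxidatively to a cobaltacyclopentadiene of trivalent cobalt; this forms C3a–C7a and so closes the five-membered nitrogen ring (N1–C2–C3–C3a–C7a) by joining the two inner alkyne carbons across the three-atom tether. Coordination of 11 and its insertion into a Co–C bond (or direct [4+2] addition across C4 and C7 of the metallacycle), followed by reductive elimination, forms C4–C5 and C6–C7, closes the benzene ring and returns monovalent cobalt. The closest known reaction types are the CpCo(CO)2-catalysed cocyclisation of 1,6-diynes with bis(trimethylsilyl)acetylene to ortho-bis(silyl)arenes and the cobalt- and rhodium-catalysed cyclotrimerisations of ynamide diynes to fused aminoarenes and indolines. No stereocentre is formed. Regiochemistry cannot vary, since the tether fixes the diyne and 11 is symmetrical. The step needs chemoselectivity for cross- over self-cyclisation of 10: 11 is too hindered to trimerise with itself and is therefore used as solvent, while slow addition keeps the stationary concentration of 10 low.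

Step 6
Reactants: 12 methyl 5,6-bis(trimethylsilyl)indoline-1-carboxylate
Product: 14 1-methyl-5,6-bis(trimethylsilyl)indoline, via N-formylindoline 13 (not isolated)
Conditions: LiAlH4 (3 equiv), THF, 0 °C to reflux; Fieser work-up
Reagents that add atoms: none
Why: Hydride reduction of an N-aryl methyl carbamate through the formamide to the N-methyl amine, so that the carbamate carbon becomes the N-methyl carbon; aryl–silicon bonds are inert to LiAlH4.

Step 7
Reactants: 14 1-methyl-5,6-bis(trimethylsilyl)indoline
Product: 15 1-methyl-5,6-bis(trimethylsilyl)-1H-indole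
Conditions: activated MnO2 (15 equiv), CH2Cl2, rt
Reagents that add atoms: none
Why: MnO2 dehydrogenation of an N-alkylindoline to the indole, driven by aromatisation and run under neutral conditions that should not touch the aryl silanes.

Step 8
Reactants: 15 1-methyl-5,6-bis(trimethylsilyl)-1H-indole; 16 N,N-dimethylmethyleneiminium iodide (Eschenmoser's salt)
Product: 17 1-methyl-5,6-bis(trimethylsilyl)gramine, i.e. N,N-dimethyl-1-[1-methyl-5,6-bis(trimethylsilyl)-1H-indol-3-yl]methanamine
Conditions: CH2Cl2/MeCN, 0 °C to rt; aq NaOH work-up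
Reagents that add atoms: none
Why: Mannich aminomethylation at the nucleophilic C3 of the indole with a preformed iminium salt; no acid is added, so protodesilylation of the strained ortho-bis(silyl)arene is avoided.

Step 9
Reactants: 17 1-methyl-5,6-bis(trimethylsilyl)gramine
Product: 19 2-bromo-1-methyl-5,6-bis(trimethylsilyl)gramine, via 2-lithiogramine 18 (not isolated)
Conditions: n-BuLi (1.3 equiv), THF, −78 to 0 °C; BrCCl2CCl2Br (1.4 equiv), −78 °C to rt
Reagents that add atoms: 1,2-dibromo-1,1,2,2-tetrachloroethane, BrC(Cl)(Cl)C(Cl)(Cl)Br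
Why: Directed C2 lithiation of a 1-methylgramine (the most acidic ring C–H, α to N1, with lithium held by the side-chain amine) and trapping with an electrophilic bromine donor; the aryl silanes tolerate n-BuLi where aryl bromides would undergo exchange.

Step 10
Reactants: 19 2-bromo-1-methyl-5,6-bis(trimethylsilyl)gramine
Product: 21 2,5,6-tribromo-1-methylgramine, via 5-bromo-6-silyl gramine 20 (not isolated)
Conditions: Br2 (2.3 equiv), NaOAc (3 equiv), AcOH/CH2Cl2, 0 to 40 °C; aq Na2S2O3, then aq NaOH
Reagents that add atoms: bromine, BrBr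
Why: Stepwise electrophilic ipso-bromodesilylation of an ortho-bis(silyl)arene through β-silicon-stabilised arenium ions (C5, para to N1, first), run in acetic acid so that the side-chain amine is protonated, which should suppress attack at C3 with loss of the aminomethyl group and oxidation at nitrogen.

**Compound list**

1 | but-3-yn-1-amine | C#CCCN | starting material
2 | methyl chloroformate | COC(=O)Cl | starting material
3 | methyl but-3-yn-1-ylcarbamate | C#CCCNC(=O)OC | intermediate
4 | dilithiated carbamate (N-lithio, C-lithio derivative of 3) | [Li]C#CCCN([Li])C(=O)OC | intermediate (not isolated)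
5 | methyl N-(trimethylsilyl)-N-[4-(trimethylsilyl)but-3-yn-1-yl]carbamate | COC(=O)N(CCC#C[Si](C)(C)C)[Si](C)(C)C | intermediate (not isolated)
6 | methyl [4-(trimethylsilyl)but-3-yn-1-yl]carbamate | COC(=O)NCCC#C[Si](C)(C)C | intermediate
7 | (bromoethynyl)triisopropylsilane | CC(C)[Si](C#CBr)(C(C)C)C(C)C | starting material
8 | methyl N-[(triisopropylsilyl)ethynyl]-N-[4-(trimethylsilyl)but-3-yn-1-yl]carbamate | COC(=O)N(CCC#C[Si](C)(C)C)C#C[Si](C(C)C)(C(C)C)C(C)C | intermediate
9 | methyl N-(but-3-yn-1-yl)-N-[(triisopropylsilyl)ethynyl]carbamate | C#CCCN(C#C[Si](C(C)C)(C(C)C)C(C)C)C(=O)OC | intermediate (not isolated)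
10 | methyl N-(but-3-yn-1-yl)-N-ethynylcarbamate | C#CCCN(C#C)C(=O)OC | intermediate
11 | bis(trimethylsilyl)acetylene | C[Si](C)(C)C#C[Si](C)(C)C | starting material
12 | methyl 5,6-bis(trimethylsilyl)indoline-1-carboxylate | COC(=O)N1CCc2cc([Si](C)(C)C)c([Si](C)(C)C)cc21 | intermediate
13 | 5,6-bis(trimethylsilyl)indoline-1-carbaldehyde | O=CN1CCc2cc([Si](C)(C)C)c([Si](C)(C)C)cc21 | intermediate (not isolated)
14 | 1-methyl-5,6-bis(trimethylsilyl)indoline | CN1CCc2cc([Si](C)(C)C)c([Si](C)(C)C)cc21 | intermediate
15 | 1-methyl-5,6-bis(trimethylsilyl)-1H-indole | Cn1ccc2cc([Si](C)(C)C)c([Si](C)(C)C)cc21 | intermediate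
16 | N,N-dimethylmethyleneiminium iodide | C=[N+](C)C.[I-] | starting material
17 | 1-methyl-5,6-bis(trimethylsilyl)gramine | CN(C)Cc1cn(C)c2cc([Si](C)(C)C)c([Si](C)(C)C)cc12 | intermediate
18 | 2-lithio-1-methyl-5,6-bis(trimethylsilyl)gramine | [Li]c1n(C)c2cc([Si](C)(C)C)c([Si](C)(C)C)cc2c1CN(C)C | intermediate (not isolated)
19 | 2-bromo-1-methyl-5,6-bis(trimethylsilyl)gramine | CN(C)Cc1c(Br)n(C)c2cc([Si](C)(C)C)c([Si](C)(C)C)cc12 | intermediate
20 | 2,5-dibromo-1-methyl-6-(trimethylsilyl)gramine | CN(C)Cc1c(Br)n(C)c2cc([Si](C)(C)C)c(Br)cc12 | intermediate (not isolated)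
21 | 2,5,6-tribromo-1-methylgramine | CN(C)Cc1c(Br)n(C)c2cc(Br)c(Br)cc12 | target

**Step count**

Total: 10 steps. Longest linear sequence: 10 steps (from 1).

**Steps most likely to fail**

Step 5. The terminal ynamide diyne may decompose thermally, oligomerise with itself, or be diverted by carbonyl insertion to a cyclopentadienone complex before the cobaltacycle is captured by the hindered alkyne. The fallback changes the nitrogen group to a sulfonyl group, the class of ynamide that is thermally most robust and best established in cobalt cyclotrimerisations, and brings in the N-methyl group separately. It sets out from 1 and comes back at 14.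
- Tosylation of 1 (TsCl, Et3N, CH2Cl2) gives N-(but-3-yn-1-yl)-4-methylbenzenesulfonamide F1.
- Deprotonation of the N–H with KN(SiMe3)2 in toluene and reaction with (trimethylsilylethynyl)phenyliodonium triflate gives N-(but-3-yn-1-yl)-4-methyl-N-[(trimethylsilyl)ethynyl]benzenesulfonamide F2. No alkyne protection is needed, since the sulfonamide N–H is far more acidic than the alkyne C–H and no copper acetylide is involved.
- TBAF gives N-(but-3-yn-1-yl)-N-ethynyl-4-methylbenzenesulfonamide F3.
- Cocyclisation with 11 under CpCo(CO)2 gives 1-[(4-methylphenyl)sulfonyl]-5,6-bis(trimethylsilyl)indoline F4.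
- Mg in MeOH with sonication removes the sulfonyl group and gives 5,6-bis(trimethylsilyl)indoline F5.
- Reductive methylation (aqueous formaldehyde, NaBH(OAc)3) returns to 14.

Step 10. Bromine may attack C3 and expel the aminomethyl side chain (retro-Mannich-type ipso substitution), oxidise the amine, or be outrun by protodesilylation so that a bromine is missing at C5 or C6. The fallback carries C3 as an aldehyde through both halogenations and makes the amine last. It sets out from 15 and comes back at 21.
- Vilsmeier formylation (POCl3, DMF; aq NaOH) gives 1-methyl-5,6-bis(trimethylsilyl)-1H-indole-3-carbaldehyde F6.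
- A one-pot sequence of in-situ aldehyde protection with LiN(Me)CH2CH2NMe2, C2 lithiation with n-BuLi, quench with BrCCl2CCl2Br and aqueous work-up gives 2-bromo-1-methyl-5,6-bis(trimethylsilyl)-1H-indole-3-carbaldehyde F7.
- Br2/NaOAc/AcOH then carries out the double ipso-bromodesilylation on a substrate that has no amine and a deactivated pyrrole ring, giving 2,5,6-tribromo-1-methyl-1H-indole-3-carbaldehyde F8.
- Reductive amination (Me2NH, NaBH(OAc)3, 1,2-dichloroethane) gives 21.

Step 9. Metalation may be incomplete or occur at the wrong site (C4 or a silyl methyl group), or the bromine donor may react with the tertiary amine by electron transfer or quaternisation. The fallback brominates C2 before the amine is present. It sets out from 15 and comes back at 19.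
- C2 lithiation of 15 (n-BuLi, THF, 0 °C), the inherent site of deprotonation of 1-methylindoles, and quench with BrCCl2CCl2Br give 2-bromo-1-methyl-5,6-bis(trimethylsilyl)-1H-indole F9.
- Mannich reaction of F9 with 16 at C3 returns to 19.

**Further compounds**

F1 | step 5 | N-(but-3-yn-1-yl)-4-methylbenzenesulfonamide | Cc1ccc(cc1)S(=O)(=O)NCCC#C
F2 | step 5 | N-(but-3-yn-1-yl)-4-methyl-N-[(trimethylsilyl)ethynyl]benzenesulfonamide | Cc1ccc(cc1)S(=O)(=O)N(CCC#C)C#C[Si](C)(C)C
F3 | step 5 | N-(but-3-yn-1-yl)-N-ethynyl-4-methylbenzenesulfonamide | Cc1ccc(cc1)S(=O)(=O)N(CCC#C)C#C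
F4 | step 5 | 1-[(4-methylphenyl)sulfonyl]-5,6-bis(trimethylsilyl)indoline | Cc1ccc(cc1)S(=O)(=O)N1CCc2cc([Si](C)(C)C)c([Si](C)(C)C)cc21
F5 | step 5 | 5,6-bis(trimethylsilyl)indoline | C[Si](C)(C)c1cc2CCNc2cc1[Si](C)(C)C
F6 | step 10 | 1-methyl-5,6-bis(trimethylsilyl)-1H-indole-3-carbaldehyde | Cn1cc(C=O)c2cc([Si](C)(C)C)c([Si](C)(C)C)cc21
F7 | step 10 | 2-bromo-1-methyl-5,6-bis(trimethylsilyl)-1H-indole-3-carbaldehyde | Cn1c(Br)c(C=O)c2cc([Si](C)(C)C)c([Si](C)(C)C)cc21
F8 | step 10 | 2,5,6-tribromo-1-methyl-1H-indole-3-carbaldehyde | Cn1c(Br)c(C=O)c2cc(Br)c(Br)cc21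
F9 | step 9 | 2-bromo-1-methyl-5,6-bis(trimethylsilyl)-1H-indole | Cn1c(Br)cc2cc([Si](C)(C)C)c([Si](C)(C)C)cc21
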